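**Strategy.** The dihydropyran ring is cut at C4a–C4 and C3–C2, which turns the C3 carbinol into the boron-bearing carbon of a vinylboron ate complex. One palladium-catalysed, enantioselective conjunctive cross-coupling then joins three pieces: the aryl triflate carbon C4a of the benzo ring, a vinyl group (C4, C3) and an isopropenyl group (C2 and its methyl carbons) that migrates from boron to C3. The step exploits the aryl–CH2–CH(OH)–C(quaternary) array C4a–C4–C3–C2 of the pyran ring and sets C3. Its precursor is a bis(alkenyl)borate together with a tetrasubstituted acetophenone triflate; oxidation, acid-mediated O1–C2 closure and a Claisen–Schmidt condensation complete the chalcone.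

Key step: step 3

Remarks and assumptions on the chemistry:
- Chroman numbering is used throughout: O1, C2 (CMe2), C3 (CHOH), C4 (CH2), C4a, C5 (OMe), C6, C7, C8 (acyl), C8a. The target is (3S).
- 2′,3′-Dihydroxy-4′-methoxyacetophenone is taken as commercially available (sold as the hydrate, to be dried azeotropically).
- The (Rp,Rp) enantiomer of MandyPhos is assumed to deliver the (S)-boronate; should the sense of induction be the opposite, the equally available (Sp,Sp) ligand is used instead.

Step 1
Reactants: 1 1-(2,3-dihydroxy-4-methoxyphenyl)ethanone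
Product: 2 3-acetyl-2-hydroxy-6-methoxyphenyl trifluoromethanesulfonate
Conditions: PhNTf2 (1.05 equiv), Et3N, CH2Cl2, 0 °C → rt
Reagents that add atoms: N-phenylbis(trifluoromethanesulfonimide), O=S(=O)(N(c1ccccc1)S(=O)(=O)C(F)(F)F)C(F)(F)F
Why: Selective phenol triflation: the 2-OH is locked in a hydrogen bond to the acetyl carbonyl and is the less nucleophilic hydroxyl (the same bias that leaves it untouched in classical partial alkylations of gallacetophenones), so the mild triflyl donor should react at the 3-OH.

Step 2
Reactants: 2 3-acetyl-2-hydroxy-6-methoxyphenyl trifluoromethanesulfonate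
Product: 3 3-acetyl-6-methoxy-2-(methoxymethoxy)phenyl trifluoromethanesulfonate
Conditions: MOMCl, i-Pr2NEt, CH2Cl2, 0 °C → rt
Reagents that add atoms: chloromethyl methyl ether, COCCl
Why: O-alkylation of the remaining chelated phenol (MOM protection) removes the acidic proton before the borate coupling and gives an acetal that survives alkaline peroxide, which a free ortho-hydroxy ketone would not (Dakin oxidation).

Step 3
Reactants: 3 3-acetyl-6-methoxy-2-(methoxymethoxy)phenyl trifluoromethanesulfonate; 4 vinylboronic acid pinacol ester; 5 isopropenylmagnesium bromide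
Product: 8 1-[3-[(2S)-2-hydroxy-3-methylbut-3-en-1-yl]-4-methoxy-2-(methoxymethoxy)phenyl]ethanone, via bis(alkenyl)borate 6 (not isolated), via (S)-allylboronate 7 (not isolated)
Conditions: 4 + 5, THF, 0 °C → rt, then NaOTf (2 equiv); 3, Pd(OAc)2 (2 mol %), (Rp,Rp)-MandyPhos (1,1′-bis(diphenylphosphino)-2,2′-bis[(dimethylamino)(phenyl)methyl]ferrocene, C52H50FeN2P2, 2.4 mol %), THF, 60 °C; then 3 M NaOH, 30 % H2O2, 0 °C
Reagents that add atoms: hydrogen peroxide, OO
Why: Oxidative addition of zerovalent palladium into the C–OTf bond of 3 gives a cationic aryl–palladium complex (divalent palladium) that binds the unsubstituted vinyl group of borate 6; this π-activation triggers an anti 1,2-metallate shift of the isopropenyl group from boron to C3 while palladium bonds to C4, and reductive elimination then forms the C4–C4a bond, so that C3–C2 and C4–C4a are made in one catalytic cycle. The closest known reaction type is the enantioselective palladium-catalysed conjunctive cross-coupling of bis(alkenyl)borates with aryl triflates, here run with a Grignard-derived ate complex and NaOTf. No ring is closed in this step; the dihydropyran ring is completed in step 4 across the two new bonds. The C3 stereocentre is set under catalyst control by the planar-chiral MandyPhos ligand, which selects the face of the bound vinyl group, and the boron-to-oxygen oxidation should proceed with retention to the (S)-alcohol. The step needs chemoselectivity between the two alkenyl groups and suppression of direct Suzuki-type alkenyl transfer: the less hindered vinyl group is the better ligand for palladium while the α-substituted isopropenyl group is the better migrating group, the wide-bite-angle bisphosphine favours the metallate shift over transmetallation, NaOTf removes bromide that would block the cationic palladium site, and the ketone is safe because no free Grignard reagent remains once 6 is formed.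

Step 4
Reactants: 8 1-[3-[(2S)-2-hydroxy-3-methylbut-3-en-1-yl]-4-methoxy-2-(methoxymethoxy)phenyl]ethanone
Product: 10 1-[(3S)-3-hydroxy-5-methoxy-2,2-dimethyl-3,4-dihydro-2H-chromen-8-yl]ethanone, via free phenol 9 (not isolated)
Conditions: 1 M HCl, MeOH, rt; evaporate; then TfOH (5 mol %), CH2Cl2, 0 °C → rt
Reagents that add atoms: none
Why: Acetal methanolysis frees the phenol, and Brønsted-acid Markovnikov hydroalkoxylation of the 1,1-disubstituted alkene (6-exo-trig; the β-hydroxy tertiary cation is the same intermediate as in the classical acid-mediated 6-endo cyclisation of ortho-prenyl epoxides to 2,2-dimethylchroman-3-ols) should close O1–C2, while no bond to C3 is broken, so its (S) configuration is kept.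

Step 5
Reactants: 10 1-[(3S)-3-hydroxy-5-methoxy-2,2-dimethyl-3,4-dihydro-2H-chromen-8-yl]ethanone; 11 4-hydroxybenzaldehyde
Product: 12 (2E)-1-[(3S)-3-hydroxy-5-methoxy-2,2-dimethyl-3,4-dihydro-2H-chromen-8-yl]-3-(4-hydroxyphenyl)prop-2-en-1-one
Conditions: KOH (50 % aq., excess), EtOH, rt → 50 °C; then 1 M HCl to pH 5
Reagents that add atoms: none
Why: Claisen–Schmidt (crossed aldol) condensation: the methyl ketone enolate adds to the aldehyde and E1cB dehydration should give the thermodynamically favoured (E)-enone, while the C3 carbinol is not epimerisable under base.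

**Compound list**

1 | 1-(2,3-dihydroxy-4-methoxyphenyl)ethanone (2′,3′-dihydroxy-4′-methoxyacetophenone) | COc1ccc(C(C)=O)c(O)c1O | starting material
2 | 3-acetyl-2-hydroxy-6-methoxyphenyl trifluoromethanesulfonate | COc1ccc(C(C)=O)c(O)c1OS(=O)(=O)C(F)(F)F | intermediate
3 | 3-acetyl-6-methoxy-2-(methoxymethoxy)phenyl trifluoromethanesulfonate | COc1ccc(C(C)=O)c(OCOC)c1OS(=O)(=O)C(F)(F)F | intermediate
4 | vinylboronic acid pinacol ester (4,4,5,5-tetramethyl-2-vinyl-1,3,2-dioxaborolane) | C=CB1OC(C)(C)C(C)(C)O1 | starting material
5 | isopropenylmagnesium bromide | CC(=C)[Mg]Br | starting material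
6 | bromomagnesium isopropenyl(vinyl)(pinacolato)borate | C=C[B-]1(C(C)=C)OC(C)(C)C(C)(C)O1.[Mg+]Br | intermediate
7 | 1-[4-methoxy-2-(methoxymethoxy)-3-[(2S)-3-methyl-2-(4,4,5,5-tetramethyl-1,3,2-dioxaborolan-2-yl)but-3-en-1-yl]phenyl]ethanone | COc1ccc(C(C)=O)c(OCOC)c1C[C@H](B2OC(C)(C)C(C)(C)O2)C(C)=C | intermediate
8 | 1-[3-[(2S)-2-hydroxy-3-methylbut-3-en-1-yl]-4-methoxy-2-(methoxymethoxy)phenyl]ethanone | COc1ccc(C(C)=O)c(OCOC)c1C[C@H](O)C(C)=C | intermediate
9 | 1-[2-hydroxy-3-[(2S)-2-hydroxy-3-methylbut-3-en-1-yl]-4-methoxyphenyl]ethanone | COc1ccc(C(C)=O)c(O)c1C[C@H](O)C(C)=C | intermediate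
10 | 1-[(3S)-3-hydroxy-5-methoxy-2,2-dimethyl-3,4-dihydro-2H-chromen-8-yl]ethanone | COc1ccc(C(C)=O)c2c1C[C@H](O)C(C)(C)O2 | intermediate
11 | 4-hydroxybenzaldehyde | O=Cc1ccc(O)cc1 | starting material
12 | (2E)-1-[(3S)-3-hydroxy-5-methoxy-2,2-dimethyl-3,4-dihydro-2H-chromen-8-yl]-3-(4-hydroxyphenyl)prop-2-en-1-one | COc1ccc(C(=O)/C=C/c2ccc(O)cc2)c2c1C[C@H](O)C(C)(C)O2 | target

**Total step count:** 5
**Longest linear sequence:** 5 steps (1 → 2 → 3 → 8 → 10 → 12)

**Steps most likely to fail**

1. Step 3. Oxidative addition and turnover may be slow at the triflate flanked by two ortho oxygen substituents. Direct Suzuki-type alkenyl transfer, activation of the isopropenyl instead of the vinyl group, or weak facial selectivity may also compete. The fallback sets out from 3 and returns at 10, with C3 set by reagent control instead. Stille coupling of 3 with tributyl(3-methylbut-2-en-1-yl)stannane (Pd(PPh3)4, LiCl, DMF, 90 °C) would give 1-[4-methoxy-2-(methoxymethoxy)-3-(3-methylbut-2-en-1-yl)phenyl]ethanone F1. Shi epoxidation with the L-fructose-derived ketone (Oxone, 2KHSO5·KHSO4·K2SO4, K2CO3, MeCN/dimethoxymethane/aqueous buffer, 0 °C) would give 1-[3-{[(2S)-3,3-dimethyloxiran-2-yl]methyl}-4-methoxy-2-(methoxymethoxy)phenyl]ethanone F2; the spiro transition-state model predicts the (S)-epoxide for this ketone enantiomer. Camphorsulfonic acid in CH2Cl2 containing MeOH (2 equiv) at 0 °C would then open the epoxide 6-endo at the tertiary carbon through the aryl ether oxygen, with loss of the methoxymethyl group. The C3–O bond is untouched, so 10 is reached with the (S) configuration.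

2. Step 4. Under the acid the allylic C3–OH may ionise, which would erode the configuration or lead to 5-exo closure to an isopropenyl dihydrobenzofuran. The β-hydroxy cation may also undergo a hydride shift to a ketone. The fallback sets out from 9, which is then isolated after the methanolysis stage, and returns at 10. Intramolecular oxymercuration (Hg(OCOCF3)2, THF, rt; then aqueous NaCl) would give 1-[(3S)-2-(chloromercuriomethyl)-3-hydroxy-5-methoxy-2-methyl-3,4-dihydro-2H-chromen-8-yl]ethanone F3 as both C2 epimers, without a free carbocation. Brief demercuration (NaBH4, aqueous NaOH, THF, 0 °C, limiting hydride to spare the ketone) would turn the CH2HgCl group into the second methyl group and give 10.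

3. Step 5. The aldehyde is deactivated as its phenoxide under the basic conditions, so the aldol addition may stall and retro-aldol or Cannizzaro pathways may take over. The fallback sets out from 10 and returns at 12. Condensation of 10 with commercially available 4-(methoxymethoxy)benzaldehyde (KOH, EtOH, rt) would give (2E)-1-[(3S)-3-hydroxy-5-methoxy-2,2-dimethyl-3,4-dihydro-2H-chromen-8-yl]-3-[4-(methoxymethoxy)phenyl]prop-2-en-1-one F4. Acetal cleavage (3 M HCl, MeOH, 50 °C) would then give 12.

**Further compounds**

F1 | step 3 | 1-[4-methoxy-2-(methoxymethoxy)-3-(3-methylbut-2-en-1-yl)phenyl]ethanone | COc1ccc(C(C)=O)c(OCOC)c1CC=C(C)C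
F2 | step 3 | 1-[3-{[(2S)-3,3-dimethyloxiran-2-yl]methyl}-4-methoxy-2-(methoxymethoxy)phenyl]ethanone | COc1ccc(C(C)=O)c(OCOC)c1C[C@@H]2OC2(C)C
F3 | step 4 | 1-[(3S)-2-(chloromercuriomethyl)-3-hydroxy-5-methoxy-2-methyl-3,4-dihydro-2H-chromen-8-yl]ethanone (both C2 epimers) | COc1ccc(C(C)=O)c2c1C[C@H](O)C(C)(C[Hg]Cl)O2
F4 | step 5 | (2E)-1-[(3S)-3-hydroxy-5-methoxy-2,2-dimethyl-3,4-dihydro-2H-chromen-8-yl]-3-[4-(methoxymethoxy)phenyl]prop-2-en-1-one | COc1ccc(C(=O)/C=C/c2ccc(OCOC)cc2)c2c1C[C@H](O)C(C)(C)O2
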